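**Plan**
- Retrosynthesis cuts the two ring B bonds C1–C8a and C4–C4a (aryne plus furan), the bond between furan C3 and the side-chain carbonyl carbon (Weinreb ketone synthesis) and the isovalerate C–O bond; the C5/C8 hydroxyls trace back to methyl ethers, the C1/C4 oxygens to the furan oxygen and O2.
- Enabling feature: ring B carries its only carbon substituent at C2, so C1–C4 are the four carbons of a 3-substituted furan, and the C4a–C8a edge of ring A, with oxygen on both neighbours (C5, C8), is the reacting bond of a symmetrical 3,6-dimethoxybenzyne.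
- Forward: ring A is made as an ortho-silylaryl triflate from 2,5-dimethoxyphenol; the chain is joined to 3-lithiofuran as a ketone, reduced and acylated; ring B then closes in the aryne–furan cycloaddition.
- Ring B is taken to the quinone (bridge isomerisation, aerobic oxidation) and the methyl ethers are exchanged for hydroxyls by reductive acetylation, oxidative demethylation and selective aryl acetate cleavage.
- Stereochemistry: the single (S)-carbinol centre comes from oxazaborolidine-catalysed reduction of the furyl ketone and is not touched afterwards; the bridgehead centres of the cycloadduct are transient.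

Key step: step 8

Remark on numbering: naphthalene positions are those of the target (ring B = C1–C4 with the side chain on C2, ring A = C5–C8).
Remark on the chemistry: 5,8-dihydroxy-1,4-naphthoquinones exchange their quinonoid and benzenoid rings by fast double proton transfer, so the dihydroxyquinone released in the last step with the side chain on the benzenoid ring is taken to be the same compound as the target as drawn.

**Route**

Step 1
Reactants: 1 2,5-dimethoxyphenol
Product: 2 2,5-dimethoxyphenyl N-(propan-2-yl)carbamate
Conditions: i-PrNCO (1.5 equiv), Et3N (0.2 equiv), CH2Cl2, rt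
Reagents that add atoms: isopropyl isocyanate, CC(C)N=C=O
Why: Amine-catalysed addition of the phenol O–H across the isocyanate (carbamoylation) installs a group that directs ortho-metalation and can later be removed under mild base.

Step 2
Reactants: 2 2,5-dimethoxyphenyl N-(propan-2-yl)carbamate
Product: 6 3,6-dimethoxy-2-(trimethylsilyl)phenyl N-(propan-2-yl)carbamate, via N-silyl carbamate 3 (not isolated), via aryllithium 4 (not isolated), via N,C-disilyl carbamate 5 (not isolated)
Conditions: t-BuMe2SiOTf (1.1 equiv), TMEDA (1.1 equiv), Et2O, 0 °C to rt; then TMEDA (2 equiv), n-BuLi (2 equiv), −78 °C; then Me3SiCl (3 equiv), −78 °C to rt; aq NaHSO4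
Reagents that add atoms: chlorotrimethylsilane, C[Si](C)(C)Cl
Why: Directed ortho-metalation of an aryl carbamate: transient N-silylation masks the N–H, the O-carbamate and the neighbouring methoxy group together direct n-BuLi to the one position lying between them, the aryllithium is silylated at −78 °C before an anionic Fries shift can set in, and the N-silyl group is lost on acidic work-up.

Step 3
Reactants: 6 3,6-dimethoxy-2-(trimethylsilyl)phenyl N-(propan-2-yl)carbamate
Product: 8 3,6-dimethoxy-2-(trimethylsilyl)phenyl trifluoromethanesulfonate, via silylphenol 7 (not isolated)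
Conditions: 1,8-diazabicyclo[5.4.0]undec-7-ene (DBU, 1.5 equiv), Et2NH (1.2 equiv), MeCN, 40 °C; then PhNTf2 (1.5 equiv), rt
Reagents that add atoms: N-phenylbis(trifluoromethanesulfonimide), O=S(=O)(N(c1ccccc1)S(=O)(=O)C(F)(F)F)C(F)(F)F
Why: DBU removes the carbamate N–H proton and E1cB loss of isopropyl isocyanate (scavenged by diethylamine) frees the phenoxide, which is triflated in the same flask, the established one-pot carbamate-to-triflate conversion for ortho-silylaryl triflates that avoids protodesilylation.

Step 4
Reactants: 9 4-methylpent-3-enoic acid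
Product: 10 N-methoxy-N,4-dimethylpent-3-enamide
Conditions: MeNHOMe·HCl (1.2 equiv), 1-ethyl-3-(3-dimethylaminopropyl)carbodiimide hydrochloride (EDC·HCl, 1.2 equiv), N-methylmorpholine (2.5 equiv), CH2Cl2, 0 °C to rt
Reagents that add atoms: N,O-dimethylhydroxylamine hydrochloride, CNOC.Cl
Why: Carbodiimide-mediated amide coupling under weakly basic conditions should give the Weinreb amide without moving the β,γ-alkene into conjugation.

Step 5
Reactants: 11 3-bromofuran; 10 N-methoxy-N,4-dimethylpent-3-enamide
Product: 14 1-(furan-3-yl)-4-methylpent-3-en-1-one, via 3-lithiofuran 12 (not isolated), via lithium hemiaminal 13 (not isolated)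
Conditions: n-BuLi (1.05 equiv), THF, −78 °C; then 10, −78 °C; aq NH4Cl at −78 °C
Reagents that add atoms: none
Why: Bromine–lithium exchange at −78 °C gives 3-lithiofuran without migration to the 2-position, and its addition to the Weinreb amide stops at the chelated tetrahedral adduct, which releases the ketone only on quench (Weinreb ketone synthesis).

Step 6
Reactants: 14 1-(furan-3-yl)-4-methylpent-3-en-1-one
Product: 16 (1S)-1-(furan-3-yl)-4-methylpent-3-en-1-ol, via catechol borate 15 (not isolated)
Conditions: (R)-2-methyl-CBS-oxazaborolidine [(3aR)-1-methyl-3,3-diphenyltetrahydro-1H,3H-pyrrolo[1,2-c][1,3,2]oxazaborole] (0.2 equiv), catecholborane (1.8 equiv), toluene, −78 °C; then MeOH, aq NaOH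
Reagents that add atoms: none
Why: Corey–Bakshi–Shibata reduction, in which the ketone binds the ring boron with the planar furyl group as the large substituent turned away from the catalyst and hydride is delivered to the Re face, so that the (R)-catalyst should give the (S)-carbinol as with aryl alkyl ketones, while catecholborane leaves the trisubstituted alkene alone at −78 °C.

Step 7
Reactants: 16 (1S)-1-(furan-3-yl)-4-methylpent-3-en-1-ol; 17 3-methylbutanoyl chloride
Product: 18 (1S)-1-(furan-3-yl)-4-methylpent-3-en-1-yl 3-methylbutanoate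
Conditions: pyridine (2 equiv), 4-(dimethylamino)pyridine (0.05 equiv), CH2Cl2, 0 °C to rt
Reagents that add atoms: none
Why: Base-mediated O-acylation with the acid chloride breaks no bond at the stereocentre and keeps the medium basic, so the acid-sensitive 3-furyl carbinol cannot ionise.

Step 8
Reactants: 8 3,6-dimethoxy-2-(trimethylsilyl)phenyl trifluoromethanesulfonate; 18 (1S)-1-(furan-3-yl)-4-methylpent-3-en-1-yl 3-methylbutanoate
Product: 20 (1S)-1-(5,8-dimethoxy-1,4-dihydro-1,4-epoxynaphthalen-2-yl)-4-methylpent-3-en-1-yl 3-methylbutanoate (both bridgehead diastereomers), via 3,6-dimethoxybenzyne 19 (not isolated)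
Conditions: CsF (3 equiv), MeCN, rt, 8 (1.4 equiv) added slowly
Reagents that add atoms: none
Why: Fluoride attacks silicon and the aryl anion expels the ortho triflate, releasing 3,6-dimethoxybenzyne 19 at low steady-state concentration, which adds suprafacially across C2 and C5 of the furan in a concerted [4+2] cycloaddition, the closest known reaction type being the Diels–Alder trapping of silyl-triflate-derived arynes by furans. Ring B closes as a six-membered carbocycle by this intermolecular [4+2] annulation, the bonds C1–C8a and C4–C4a forming together and the furan oxygen remaining as a 1,4-bridge. The two bridgehead carbons become stereocentres that are cis by necessity of the bridge; their sense relative to the (S)-carbinol is not controlled and need not be, because both are erased when the bridge is opened in step 9. No regiocontrol is needed, since the aryne is symmetrical about its reacting bond. The selectivity that matters is chemoselectivity for the furan diene over an ene or [2+2] reaction at the trisubstituted alkene, which the much higher reactivity of furan as a 4π partner and the slow release of the aryne should secure. CsF in MeCN at room temperature is too mild to touch the ester or the carbinol stereocentre.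

Step 9
Reactants: 20 (1S)-1-(5,8-dimethoxy-1,4-dihydro-1,4-epoxynaphthalen-2-yl)-4-methylpent-3-en-1-yl 3-methylbutanoate
Product: 23 (1S)-1-(5,8-dimethoxy-1,4-dioxo-1,4-dihydronaphthalen-2-yl)-4-methylpent-3-en-1-yl 3-methylbutanoate, via 2-substituted 1-naphthol 21 (not isolated), via 3-substituted 1-naphthol 22 (not isolated)
Conditions: [Rh(CO)2Cl]2 (2.5 mol%), CH2Cl2, rt; evaporate; then [N,N′-bis(salicylidene)ethylenediaminato]cobalt, Co(salen) (10 mol%), O2 (1 atm), DMF, rt
Reagents that add atoms: dioxygen, O=O
Why: Monovalent rhodium inserts into a strained bridgehead C–O bond and the allylrhodium alkoxide collapses to a 1-naphthol under neutral conditions (the known isomerisation of 1,4-epoxy-1,4-dihydronaphthalenes), after which cobalt-catalysed aerobic phenol oxidation at the free para position converts either regioisomeric naphthol into the same 1,4-quinone, and taking the crude naphthols straight on shortens the time in which the ortho-hydroxybenzylic ester could ionise.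

Step 10
Reactants: 23 (1S)-1-(5,8-dimethoxy-1,4-dioxo-1,4-dihydronaphthalen-2-yl)-4-methylpent-3-en-1-yl 3-methylbutanoate
Product: 25 (1S)-1-[1,4-bis(acetyloxy)-5,8-dimethoxynaphthalen-2-yl]-4-methylpent-3-en-1-yl 3-methylbutanoate, via hydroquinone 24 (not isolated)
Conditions: Zn dust (5 equiv), Ac2O, pyridine, 0 °C to rt
Reagents that add atoms: acetic anhydride, CC(=O)OC(C)=O
Why: Reductive acetylation, in which zinc reduces the quinone and the hydroquinone is acetylated as it forms, which should outrun expulsion of the side-chain carboxylate and leaves ring B electron-poor so that the next oxidation addresses ring A only.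

Step 11
Reactants: 25 (1S)-1-[1,4-bis(acetyloxy)-5,8-dimethoxynaphthalen-2-yl]-4-methylpent-3-en-1-yl 3-methylbutanoate
Product: 26 (1S)-1-[1,4-bis(acetyloxy)-5,8-dioxo-5,8-dihydronaphthalen-2-yl]-4-methylpent-3-en-1-yl 3-methylbutanoate
Conditions: (NH4)2Ce(NO3)6 (2.5 equiv), MeCN–H2O, 0 °C, short contact time
Reagents that add atoms: water, O
Why: Oxidative demethylation of a para-dimethoxyarene by tetravalent cerium (two one-electron oxidations, water adding at the ipso carbons and methanol leaving) forms the quinone in ring A, while the acetylated ring and the alkyl ester are inert and the alkene should survive brief exposure at 0 °C, as in closely related prenylated naphthalenes.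

Step 12
Reactants: 26 (1S)-1-[1,4-bis(acetyloxy)-5,8-dioxo-5,8-dihydronaphthalen-2-yl]-4-methylpent-3-en-1-yl 3-methylbutanoate
Product: 28 isovalerylalkannin [(1S)-1-(5,8-dihydroxy-1,4-dioxo-1,4-dihydronaphthalen-2-yl)-4-methylpent-3-en-1-yl 3-methylbutanoate], via ring A quinone tautomer 27 (not isolated)
Conditions: K2CO3 (2.2 equiv), MeOH, 0 °C, argon, short reaction time; then aq HCl to pH 4
Reagents that add atoms: none
Why: Base-mediated methanolysis distinguishes the two aryl acetates, which sit next to a quinone carbonyl and carry a phenoxide leaving group, from the β-branched secondary alkyl ester, so only the acetates should be cleaved at 0 °C, and the liberated dihydroxyquinone is the proton-transfer tautomer of the target.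

**Compound list**

1 | 2,5-dimethoxyphenol | COc1ccc(OC)c(O)c1 | starting material
2 | 2,5-dimethoxyphenyl N-(propan-2-yl)carbamate | COc1ccc(OC)c(OC(=O)NC(C)C)c1 | intermediate
3 | 2,5-dimethoxyphenyl N-(tert-butyldimethylsilyl)-N-(propan-2-yl)carbamate | COc1ccc(OC)c(OC(=O)N(C(C)C)[Si](C)(C)C(C)(C)C)c1 | intermediate (not isolated)
4 | 6-lithio derivative of 3 (lithium between the carbamate oxygen and a methoxy group) | COc1ccc(OC)c(OC(=O)N(C(C)C)[Si](C)(C)C(C)(C)C)c1[Li] | intermediate (not isolated)
5 | 3,6-dimethoxy-2-(trimethylsilyl)phenyl N-(tert-butyldimethylsilyl)-N-(propan-2-yl)carbamate | COc1ccc(OC)c(OC(=O)N(C(C)C)[Si](C)(C)C(C)(C)C)c1[Si](C)(C)C | intermediate (not isolated)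
6 | 3,6-dimethoxy-2-(trimethylsilyl)phenyl N-(propan-2-yl)carbamate | COc1ccc(OC)c(OC(=O)NC(C)C)c1[Si](C)(C)C | intermediate
7 | 3,6-dimethoxy-2-(trimethylsilyl)phenol | COc1ccc(OC)c(O)c1[Si](C)(C)C | intermediate (not isolated)
8 | 3,6-dimethoxy-2-(trimethylsilyl)phenyl trifluoromethanesulfonate | COc1ccc(OC)c([Si](C)(C)C)c1OS(=O)(=O)C(F)(F)F | intermediate
9 | 4-methylpent-3-enoic acid | CC(C)=CCC(=O)O | starting material
10 | N-methoxy-N,4-dimethylpent-3-enamide | CC(C)=CCC(=O)N(C)OC | intermediate
11 | 3-bromofuran | Brc1ccoc1 | starting material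
12 | 3-lithiofuran | [Li]c1ccoc1 | intermediate (not isolated)
13 | lithium 1-(furan-3-yl)-1-[methoxy(methyl)amino]-4-methylpent-3-en-1-olate | CC(C)=CCC(O[Li])(N(C)OC)c1ccoc1 | intermediate (not isolated)
14 | 1-(furan-3-yl)-4-methylpent-3-en-1-one | CC(C)=CCC(=O)c1ccoc1 | intermediate
15 | 2-{[(1S)-1-(furan-3-yl)-4-methylpent-3-en-1-yl]oxy}-1,3,2-benzodioxaborole | CC(C)=CC[C@H](OB1Oc2ccccc2O1)c1ccoc1 | intermediate (not isolated)
16 | (1S)-1-(furan-3-yl)-4-methylpent-3-en-1-ol | CC(C)=CC[C@H](O)c1ccoc1 | intermediate
17 | 3-methylbutanoyl chloride | CC(C)CC(Cl)=O | starting material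
18 | (1S)-1-(furan-3-yl)-4-methylpent-3-en-1-yl 3-methylbutanoate | CC(C)=CC[C@H](OC(=O)CC(C)C)c1ccoc1 | intermediate
19 | 3,6-dimethoxybenzyne (1,4-dimethoxycyclohexa-1,3-dien-5-yne) | COC1=CC=C(OC)C#C1 | intermediate (not isolated)
20 | (1S)-1-(5,8-dimethoxy-1,4-dihydro-1,4-epoxynaphthalen-2-yl)-4-methylpent-3-en-1-yl 3-methylbutanoate, mixture of the two bridgehead diastereomers carried on together | CC(C)=CC[C@H](OC(=O)CC(C)C)C1=CC2OC1c1c(OC)ccc(OC)c12 | intermediate
21 | (1S)-1-(1-hydroxy-5,8-dimethoxynaphthalen-2-yl)-4-methylpent-3-en-1-yl 3-methylbutanoate | CC(C)=CC[C@H](OC(=O)CC(C)C)c1ccc2c(OC)ccc(OC)c2c1O | intermediate (not isolated)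
22 | (1S)-1-(4-hydroxy-5,8-dimethoxynaphthalen-2-yl)-4-methylpent-3-en-1-yl 3-methylbutanoate | CC(C)=CC[C@H](OC(=O)CC(C)C)c1cc(O)c2c(OC)ccc(OC)c2c1 | intermediate (not isolated)
23 | (1S)-1-(5,8-dimethoxy-1,4-dioxo-1,4-dihydronaphthalen-2-yl)-4-methylpent-3-en-1-yl 3-methylbutanoate | CC(C)=CC[C@H](OC(=O)CC(C)C)C1=CC(=O)c2c(OC)ccc(OC)c2C1=O | intermediate
24 | (1S)-1-(1,4-dihydroxy-5,8-dimethoxynaphthalen-2-yl)-4-methylpent-3-en-1-yl 3-methylbutanoate | CC(C)=CC[C@H](OC(=O)CC(C)C)c1cc(O)c2c(OC)ccc(OC)c2c1O | intermediate (not isolated)
25 | (1S)-1-[1,4-bis(acetyloxy)-5,8-dimethoxynaphthalen-2-yl]-4-methylpent-3-en-1-yl 3-methylbutanoate | CC(C)=CC[C@H](OC(=O)CC(C)C)c1cc(OC(C)=O)c2c(OC)ccc(OC)c2c1OC(C)=O | intermediate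
26 | (1S)-1-[1,4-bis(acetyloxy)-5,8-dioxo-5,8-dihydronaphthalen-2-yl]-4-methylpent-3-en-1-yl 3-methylbutanoate | CC(C)=CC[C@H](OC(=O)CC(C)C)c1cc(OC(C)=O)c2c(c1OC(C)=O)C(=O)C=CC2=O | intermediate
27 | (1S)-1-(1,4-dihydroxy-5,8-dioxo-5,8-dihydronaphthalen-2-yl)-4-methylpent-3-en-1-yl 3-methylbutanoate (first-formed tautomer of 28) | CC(C)=CC[C@H](OC(=O)CC(C)C)c1cc(O)c2c(c1O)C(=O)C=CC2=O | intermediate (not isolated)
28 | isovalerylalkannin, (1S)-1-(5,8-dihydroxy-1,4-dioxo-1,4-dihydronaphthalen-2-yl)-4-methylpent-3-en-1-yl 3-methylbutanoate | CC(C)=CC[C@H](OC(=O)CC(C)C)C1=CC(=O)c2c(O)ccc(O)c2C1=O | target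

**Count and risks**

Total steps: 12. Longest linear sequence: 9 steps (steps 4 to 12, from 4-methylpent-3-enoic acid or 3-bromofuran); the aryne arm (steps 1 to 3) joins at step 8.

Steps most likely to fail:

Step 9. Once the electron-rich naphthols are unveiled, the side-chain C–O bond may ionise: the ortho hydroxyl can assist expulsion of isovalerate, and rhodium may ionise the allylic ester of 20. The fallback replaces the carboxylate by a silyl ether for the annulation and the oxidation of ring B. It sets out from alcohol 16 and comes back at quinone 23. Silylation of 16 (t-BuMe2SiCl, imidazole, DMF) would give tert-butyl{[(1S)-1-(furan-3-yl)-4-methylpent-3-en-1-yl]oxy}dimethylsilane F1. Cycloaddition with the aryne from 8 under the conditions of step 8 would give the silyloxy epoxynaphthalene F2. [Rh(CO)2Cl]2 would open it to the 1-hydroxy naphthol F3 and the 4-hydroxy naphthol F4, and Co(salen) with O2 would oxidise both to the silyloxy quinone F5. HF·pyridine in MeCN would then free the hydroxy quinone F6, and acylation with 17 (pyridine, 4-(dimethylamino)pyridine, CH2Cl2) rejoins the route at 23.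

Step 12. Chemoselectivity between the aryl acetates and the side-chain ester may be incomplete, through concurrent methanolysis of the isovalerate or base-induced degradation of the dihydroxyquinone. The fallback gives up selectivity in the cleavage and restores it in an acylation. It sets out from 26 and comes back at 28. All three esters would be saponified (1 M NaOH, degassed MeOH–H2O, 0 °C to rt, then HCl) to alkannin F7. The side-chain hydroxyl alone would then be esterified with 3-methylbutanoic acid, N,N′-dicyclohexylcarbodiimide and catalytic 4-(dimethylamino)pyridine in CH2Cl2 at 0 °C, the two phenolic hydroxyls being held in hydrogen bonds to the quinone carbonyls and therefore unreactive.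

Step 6. Facial discrimination between the small 3-furyl group and the primary alkyl chain may be insufficient, or uncatalysed background reduction may erode the enantiomeric purity. The fallback sets the stereocentre in a C–C bond formation. It sets out from 11 and comes back at 16. 3-Lithiofuran 12 made from 11 would be formylated with DMF to furan-3-carbaldehyde F8. Brown allylboration with (−)-B-allyldiisopinocampheylborane (the reagent derived from (+)-α-pinene; Et2O, −78 °C; then NaOH, H2O2) should give (1S)-1-(furan-3-yl)but-3-en-1-ol F9 through the chair-like six-membered transition state. Cross-metathesis with excess 2-methylbut-2-ene, catalysed by the second-generation Grubbs catalyst [1,3-bis(2,4,6-trimethylphenyl)imidazolidin-2-ylidene]dichloro(benzylidene)(tricyclohexylphosphine)ruthenium, would install the trisubstituted alkene and give 16.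

**Further compounds**

F1 | step 9 | tert-butyl{[(1S)-1-(furan-3-yl)-4-methylpent-3-en-1-yl]oxy}dimethylsilane | CC(C)=CC[C@H](O[Si](C)(C)C(C)(C)C)c1ccoc1
F2 | step 9 | tert-butyl{[(1S)-1-(5,8-dimethoxy-1,4-dihydro-1,4-epoxynaphthalen-2-yl)-4-methylpent-3-en-1-yl]oxy}dimethylsilane, both bridgehead diastereomers | CC(C)=CC[C@H](O[Si](C)(C)C(C)(C)C)C1=CC2OC1c1c(OC)ccc(OC)c12
F3 | step 9 | 2-[(1S)-1-{[tert-butyl(dimethyl)silyl]oxy}-4-methylpent-3-en-1-yl]-5,8-dimethoxynaphthalen-1-ol | CC(C)=CC[C@H](O[Si](C)(C)C(C)(C)C)c1ccc2c(OC)ccc(OC)c2c1O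
F4 | step 9 | 3-[(1S)-1-{[tert-butyl(dimethyl)silyl]oxy}-4-methylpent-3-en-1-yl]-5,8-dimethoxynaphthalen-1-ol | CC(C)=CC[C@H](O[Si](C)(C)C(C)(C)C)c1cc(O)c2c(OC)ccc(OC)c2c1
F5 | step 9 | 2-[(1S)-1-{[tert-butyl(dimethyl)silyl]oxy}-4-methylpent-3-en-1-yl]-5,8-dimethoxynaphthalene-1,4-dione | CC(C)=CC[C@H](O[Si](C)(C)C(C)(C)C)C1=CC(=O)c2c(OC)ccc(OC)c2C1=O
F6 | step 9 | 2-[(1S)-1-hydroxy-4-methylpent-3-en-1-yl]-5,8-dimethoxynaphthalene-1,4-dione | CC(C)=CC[C@H](O)C1=CC(=O)c2c(OC)ccc(OC)c2C1=O
F7 | step 12 | alkannin, 5,8-dihydroxy-2-[(1S)-1-hydroxy-4-methylpent-3-en-1-yl]naphthalene-1,4-dione | CC(C)=CC[C@H](O)C1=CC(=O)c2c(O)ccc(O)c2C1=O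
F8 | step 6 | furan-3-carbaldehyde | O=Cc1ccoc1
F9 | step 6 | (1S)-1-(furan-3-yl)but-3-en-1-ol | C=CC[C@H](O)c1ccoc1
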